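**Assumption:** Stipulin has no stereocentres (it is achiral), so "single enantiomer" is read as the single E-configured chalcone drawn in the SMILES. Compound numbers are assigned in the forward steps. This route is a paper proposal; nothing here has been run.

**Retrosynthetic overview**
- Stipulin ⇒ its isomer 4,4'-bis(O-prenyl)isoliquiritigenin: both aryl–prenyl C–C bonds are made last by a proposed double [1,3] O→C prenyl shift, with the O-prenyl groups doubling as phenol protection.
- Bis(O-prenyl) chalcone ⇒ Claisen–Schmidt condensation (forms the E Cα=Cβ bond) of 2-hydroxy-4-prenyloxyacetophenone with 4-prenyloxybenzaldehyde.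
- Each fragment ⇒ commercial phenol + prenyl bromide (Williamson etherification).
- No ring is formed: both benzene rings are bought intact.

**Route**

Step 1
Reactants: 1, 2,4-dihydroxyacetophenone; 2, prenyl bromide (1-bromo-3-methylbut-2-ene)
Product: 3, 1-[2-hydroxy-4-(3-methylbut-2-enyloxy)phenyl]ethanone
Conditions: 2 (1.05 equiv), K2CO3 (1.1 equiv), acetone, reflux, 6 h
Reagents that add atoms: prenyl bromide (2), CC(C)=CCBr
Why: Williamson etherification; the 2-OH is hydrogen-bonded to the ketone and poorly nucleophilic, so the weak base alkylates only the 4-OH, and SN2 at the primary allylic bromide gives the unrearranged prenyl ether.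

Step 2
Reactants: 4, 4-hydroxybenzaldehyde; 2, prenyl bromide
Product: 5, 4-(3-methylbut-2-enyloxy)benzaldehyde
Conditions: 2 (1.1 equiv), K2CO3 (1.5 equiv), DMF, rt, 12 h
Reagents that add atoms: prenyl bromide (2), CC(C)=CCBr
Why: Williamson etherification of the only phenol; the aldehyde is inert to K2CO3.

Step 3
Reactants: 3, 1-[2-hydroxy-4-(prenyloxy)phenyl]ethanone; 5, 4-(prenyloxy)benzaldehyde
Product: 6, (E)-1-[2-hydroxy-4-(3-methylbut-2-enyloxy)phenyl]-3-[4-(3-methylbut-2-enyloxy)phenyl]prop-2-en-1-one
Conditions: 50% aq KOH (8 equiv), EtOH, 0 °C → rt, 36 h; then AcOH to pH 6 at 0 °C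
Reagents that add atoms: none
Why: Claisen–Schmidt (crossed aldol) condensation; the aldehyde cannot enolise, the base-stable prenyl ethers mask both para-phenols, and E1cB dehydration under thermodynamic control gives only the E-enone (no stereocentre is formed).

Step 4
Reactants: 6, (E)-4,4'-bis(O-prenyl)isoliquiritigenin
Product: 7, stipulin, (E)-1-[2,4-dihydroxy-5-(3-methylbut-2-enyl)phenyl]-3-[4-hydroxy-3-(3-methylbut-2-enyl)phenyl]prop-2-en-1-one
Conditions: Sc(OTf)3 (10 mol %), iPr-pybox (12 mol %; either enantiomer, used only as a bulky solubilising ligand), 2,6-di-tert-butyl-4-methylpyridine (25 mol %), 4 Å MS, CH2Cl2 (0.02 M), 0 °C → rt, dark; pH 7 phosphate buffer quench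
Reagents that add atoms: none (6 and 7 are isomers, C25H28O4)
Why: Proposed new method: a chelation-relayed double [1,3] O→C prenyl shift. The Sc(III)–pybox cation binds the 2'-O/C=O chelate, the binding mode known for Sc-catalysed reactions of 2'-hydroxychalcones. The resulting pull through ring A and through the cinnamoyl π-system makes both para-O-prenyl groups oxocarbenium-like leaving sites. Each O–CH2 bond ionises to a dimethylallyl cation/aryloxide contact ion pair (low polarity, dilute, ≤ rt), which collapses through its unsubstituted CH2 terminus onto the ortho carbon next to the departing oxygen. The para positions are blocked; on ring A, C3' is flanked by two oxygens and shielded by the ligated metal, so C5' should be attacked. The hindered pyridine relays the proton to rearomatise and turn the catalyst over, and keeps the medium free of strong Brønsted acid (no chroman formation). The chelate holds O2' away from Cβ (no flavanone), and the E-alkene is not involved. Closest known reaction types: the clay (montmorillonite K10 / Florisil)-promoted [1,3] shift of aryl prenyl ethers and Lewis-acid Friedel–Crafts prenylation of phenols; to my knowledge neither has been shown as a homogeneous, buffered, twofold late-stage process on a chalcone.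

**Compound list**
1 | 2,4-dihydroxyacetophenone | CC(=O)c1ccc(O)cc1O | starting material
2 | prenyl bromide (1-bromo-3-methylbut-2-ene) | CC(C)=CCBr | starting material
3 | 1-[2-hydroxy-4-(3-methylbut-2-enyloxy)phenyl]ethanone | CC(=O)c1ccc(OCC=C(C)C)cc1O | intermediate
4 | 4-hydroxybenzaldehyde | O=Cc1ccc(O)cc1 | starting material
5 | 4-(3-methylbut-2-enyloxy)benzaldehyde | O=Cc1ccc(OCC=C(C)C)cc1 | intermediate
6 | (E)-1-[2-hydroxy-4-(prenyloxy)phenyl]-3-[4-(prenyloxy)phenyl]prop-2-en-1-one | CC(C)=CCOc1ccc(/C=C/C(=O)c2ccc(OCC=C(C)C)cc2O)cc1 | intermediate
7 | stipulin | CC(C)=CCc1cc(/C=C/C(=O)c2cc(CC=C(C)C)c(O)cc2O)ccc1O | target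

**Totals**
Total step count: 4. Longest linear sequence: 3 steps (1 → 3 → 6 → 7, or 4 → 5 → 6 → 7).

**Three steps most likely to fail**
1. **Step 4 (proposed new double O→C prenyl shift).** Risks: C3' regioisomer on ring A, loss of prenyl as isoprene, chroman formation, and intermolecular crossover giving mono- and tri-prenylated products. Fallback (known chemistry, regiochemistry fixed by halogen position): start from commercial 5-bromo-2,4-dihydroxyacetophenone and 3-bromo-4-hydroxybenzaldehyde. Protect the phenols as MOM ethers, install each prenyl group by Pd-catalysed Stille coupling with tributyl(prenyl)stannane, join the fragments by KOH Claisen–Schmidt condensation, and remove the MOM groups with HCl/MeOH.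
2. **Step 3 (Claisen–Schmidt).** Risks: slow condensation of the chelated, phenoxide-deactivated ketone, and partial flavanone formation. Fallback: reverse the order of events. Take commercial isoliquiritigenin (2',4',4-trihydroxychalcone) and bis-O-prenylate it with 2/K2CO3 in acetone; the chelated 2'-OH does not react, so this gives 6 directly.
3. **Step 1 (selective 4-O-prenylation).** Risks: competing C-prenylation or bis-alkylation. Fallback: Mitsunobu etherification of 1 with 3-methylbut-2-en-1-ol (PPh3, DIAD, THF, 0 °C), which is O-selective for the more acidic, non-chelated 4-OH under neutral conditions.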